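The runs are simulated from invented constants; the scatter is artificial.

The ochre flask cannot be holding as target what it has converted: by 12.0 min the starting material has lost 46.9%, yet target reads less, 26.3%. I take the rest to sit in the isomer of the product, and I treat target and isomer as a pre-equilibrium.

in all of them: starting material 1.5 M; temperature 35 °C
- ochre: reagent 1.1 equiv; second substrate 1 equiv; third substrate 0.20 equiv; the very flask that is asked about, followed so far
- teal: reagent 0.74 equiv; second substrate 1 equiv; third substrate 0.20 equiv; run made earlier
- flask: reagent 1.10 equiv; second substrate 1.00 equiv; third substrate 0.200 equiv; time 20 min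

- ochre (time / min: target / %, starting material / %): 0.667: 5.9, 94.1; 2.00: 13.3, 84.8; 3.00: 16.2, 79.5; 5.00: 21.9, 70.2; 8.00: 25.9, 62.2; 10.0: 26.6, 56.2; 12.0: 26.3, 53.1
- teal (time / min: target / %, starting material / %): 1.00: 4.8, 94.5; 1.50: 7.1, 91.9; 2.50: 11.1, 87.3; 4.00: 13.2, 82.3; 6.00: 17.4, 76.4; 10.0: 19.0, 69.1; 15.0: 19.1, 61.8

(scatter of a reading: 0.5 percentage points)

- north: at 20 min take out 90% of the target then present, then wait 40 min
- south-west: at 20 min raise the temperature by 25 K, then wait 40 min
- south-east: change nothing and wait 40 min more

- target, in percent of the starting material first charged, at 20 min
- the remedy with the largest gain of target, or "none" below 2 percentage points (north / south-west / south-east / none)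
- target present, with what was taken out counted in, in percent of the starting material first charged, after north
- target present, with what was taken out counted in, in percent of the starting material first charged, after south-west

- what is taken out of target is counted as made
- what may be going on: target <-> isomer of the product; reagent + target -> over-reaction product; third substrate + reagent -> third product; starting material + reagent -> target; second substrate + reagent -> second product
- the earlier runs do not show what temperature does; that part of a forecast is a guess

Teal's last reading gives 0.500: this is the pool share φ, target divided by starting material converted, which says how much of each converted point stands as target.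

Is one number enough? At 10.0 min ochre and teal give 0.607 and 0.615, though their reagent differs, 1.1 equiv against 0.74 equiv. Time does show, however: teal slides to φ by 15.0 min, so I use that latest value.

Ochre's starting material lost 3.1 percentage points in its last 2.00 min, slower than 8 points in 3.00 min earlier. Allowing 0.750 of the latest pace, I reckon 56.2% converted by 20 min, so target is 28.1%.

North takes out 25.3%, and the pool refills to φ. That makes 40.8% before further conversion, ahead of waiting by 13 points at equal conversion. φ was read at 35 °C, so for south-west I can only guess, and I choose north.

The forecast gives 24.7%, lower than mine, then north, 38% and 23%, on the ground of “a first-order, reversible target ⇌ isomer step”.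

The flask gives 28.5%, and the best remedy is south-west: 46.8% after north and 59.1% after south-west. The gains are 18 points, 31 points and, for south-east, 3.7 points.

    target ⇌ isomer of the product (K = 1.30, k = 0.130 min⁻¹, Ea = 81.0 kJ mol⁻¹, ΔH = −52.0 kJ mol⁻¹)
    reagent + target → over-reaction product (k = 0.00160 L mol⁻¹ min⁻¹, Ea = 90.0 kJ mol⁻¹)
    third substrate + reagent → third product (k = 0.150 L mol⁻¹ min⁻¹, Ea = 56.0 kJ mol⁻¹)
    starting material + reagent → target (k = 0.0550 L mol⁻¹ min⁻¹, Ea = 72.0 kJ mol⁻¹)
    second substrate + reagent → second product (k = 0.00360 L mol⁻¹ min⁻¹, Ea = 79.0 kJ mol⁻¹)
    (constants at 35 °C)

In the asked flask, target and isomer relax by their own step with a half-life of 3.01 min, short against 20 min, while target's half-life by over-reaction alone, with the reagent as charged, is 4.4 h, long against it. At 20 min the forward step to the isomer uses target 200 times faster than over-reaction does. In the asked flask, φ on the 58.1% converted by 20.0 min gives 29.1%.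

In the neighbour flask at 0.90 M, 47.7% is converted by 20.0 min, so φ gives 23.8%; the computed target there is 24.1%.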